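**One reading.** Maple keeps 66.3% of its electrophile at 80.0 min, and I start from that reading.

| flask | electrophile | nucleophile | gas | remark | time |
|---|---|---|---|---|---|
| ash | 0.067 M | 2 equiv | 19 mM (held) | run made earlier |  |
| maple | 0.20 M | 2 equiv | 19 mM (held) | run made earlier |  |
| Monday's | 0.10 M | 2.00 equiv | 19 mM (held) |  | 6.0 h |
| Saturday's | 0.10 M | 3.00 equiv | 19 mM (held) |  | 6.0 h |
| Friday's | 0.10 M | 4.50 equiv | 19 mM (held) |  | 6.0 h |

| run | time / min | electrophile / % | product / % |
|---|---|---|---|
| ash | 4.00 | 99.3 | 0.5 |
| ash | 12.0 | 97.2 | 2.5 |
| ash | 20.0 | 96.1 | 4.0 |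
| ash | 30.0 | 93.9 | 5.8 |
| ash | 40.0 | 92.2 | 7.8 |
| ash | 60.0 | 88.1 | 11.2 |
| ash | 80.0 | 85.4 | 14.8 |
| maple | 6.00 | 96.9 | 3.5 |
| maple | 8.00 | 95.2 | 4.6 |
| maple | 12.0 | 92.7 | 7.4 |
| maple | 20.0 | 88.6 | 11.5 |
| maple | 30.0 | 83.7 | 16.6 |
| maple | 50.0 | 76.2 | 24.4 |
| maple | 80.0 | 66.3 | 33.6 |

(each reading ± 0.3 percentage points)

- at the start none of the gas is in solution

1. part of the electrophile that has reacted at the end, Monday's
2. part of the electrophile that has reacted at the end, Saturday's
3. part of the electrophile that has reacted at the end, Friday's
4. what raising the equivalents of nucleophile from its lowest to its highest value here does to the part of the electrophile that has reacted (changes below 5 percentage points count as none) (it rises / it falls / no change)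

**The lifetime.** I take the rate as k·c_electrophile·c_nucleophile. If each electrophile costs two nucleophile, then at 2.00 equiv the nucleophile falls in step with the electrophile, and 1/f − 1 = t/τ, with f the part left. Here τ = 1/(k·c_nucleophile as charged), the electrophile's pseudo-first-order lifetime with the nucleophile as charged, so at fixed k the product of τ and the charged c_nucleophile stays constant.

**Electrophile amount.** By hand, more electrophile at fixed equivalents means more nucleophile and a shorter τ. Read from the last readings, ash has 7.80 h and maple 2.62 h: ash's is longer by a factor of 2.98, and maple's charge of electrophile is larger than ash's by a factor of 2.99. Scaled to Monday's charge, ash gives 5.23 h and maple 5.25 h. I carry the latter.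

**Time.** Monday's 6.0 h is 1.14 lifetimes, so with n the number of lifetimes and x the part reacted, x = n/(n + 1) gives 53.4% reacted.

**Nucleophile amount.** No run has turned this setting, so what follows is my judgement. By hand, at fixed electrophile, τ shrinks with the equivalents, and the nucleophile no longer falls in step with the electrophile. With q the equivalents over 2.00 equiv, integrating gives x = q(r − 1)/(qr − 1), where r = exp(n(1 − 1/q)). Saturday's has 1.72 lifetimes and 69.8% reacted. Friday's has 2.57 lifetimes and 85.1% reacted.

**The forecast.** It reads the same runs as second order in electrophile, judges that “nucleophile probably does not enter the rate”, and gives 54%, 54% and 54%: no change. We differ on Saturday's and Friday's.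

**The flask.** Monday's gives 53.9%, Saturday's 70.4% and Friday's 85.6%: it rises, by 32 percentage points.

    crystals ⇌ acid set free, rate k1*(cs1 - [acid set free]) while solid is left; crystals form when [acid set free] > cs1 (solubility = 21.0 mM, k = 100 h⁻¹)
    gas ⇌ free base, rate k2*(csat - [free base]) (kL = 0.690 h⁻¹)
    nucleophile + acid set free ⇌ protonated nucleophile, settled at all times (K = 14000 M⁻¹)
    acid set free + free base ⇌ salt of the base, settled at all times (K = 1100 M⁻¹)
    electrophile + nucleophile → acid set free + product (k = 0.970 M⁻¹ h⁻¹)

**The neighbour.** Saturday's has spent twice as much nucleophile as it has made product, and 0.0697 M stands as protonated nucleophile at 6.00 h. A neighbour flask, Saturday's recipe at 0.025 M of electrophile, has τ = 14.0 h, so its time is 0.429 lifetimes and the formula gives 31.6%. That neighbour reaches 32.0%.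

The readings come from a simulation from invented constants; the scatter is artificial.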